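I charged the electrophile with 1.20 equiv of nucleophile, dosed over 25 min, and with 1.10 equiv of free base on Tuesday and 1.40 equiv on Sunday.

| setting | Tuesday's | Sunday's |
|---|---|---|
| electrophile | 0.063 M | 0.063 M |
| nucleophile | 1.20 equiv (fed, over 25 min) | 1.20 equiv (fed, over 25 min) |
| free base | 1.10 equiv | 1.40 equiv |
| time | 4.0 h | 4.0 h |
| remark | the fed solution adds 0.50 times the starting volume | the fed solution adds 0.50 times the starting volume |

- for product the crystals are counted in
- charges are per starting volume, the dose included; the dosed solution carries all of it
- as a solid, counted per litre of solution: crystals
- run time (Tuesday's): 4.0 h

- part of the electrophile that has reacted at the end, Tuesday's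
- part of the electrophile that has reacted at the end, Sunday's
- what raising the equivalents of free base from its lowest to its highest value here does to the part of the electrophile that has reacted (changes below 5 percentage points count as none) (it falls / it rises / no change)

    electrophile + nucleophile ⇌ acid set free + product (K1 = 1.9, k1 = 0.32 M⁻¹ min⁻¹)
    nucleophile + acid set free ⇌ protonated nucleophile, settled at all times (K2 = 1.0 × 10⁵ M⁻¹)
    acid set free + free base ⇌ salt of the base (K3 = 2600 M⁻¹, k3 = 3.0 M⁻¹ min⁻¹)
    crystals ⇌ product, rate k4*(cs4 - [product]) while solid is left; crystals form when [product] > cs4 (cs4 = 7.1 mM, k4 = 2.5 min⁻¹)

Each electrophile that reacts gives product and sets one acid free, which the nucleophile or the free base can then bind. The nucleophile binds it in a step kept at balance and the base by a step with its own rate, so I turned that rate into a time.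

With free and protonated nucleophile equal, the base needs 505 h on Tuesday's and 397 h on Sunday's to bind acid equal to the whole electrophile charge, far longer than the 4.0 h run. In the run time that is 0.792 % and 1.01 % of the charge, so I counted two nucleophiles per electrophile. That made the nucleophile the limiting reagent and gave me a stall point, half the nucleophile equivalents read as a fraction of the electrophile charged: 60.0 %. I expected both flasks near the stall point and no change.

The forecast gave 59 % and 60 % and no change, holding that “each electrophile effectively uses two nucleophiles”.

The flasks gave 58.4 % on Tuesday's and 58.6 % on Sunday's, a change of 0.14 percentage points, so no change. The stall point is a slowing and not an end, since Tuesday's stood at 79.1 % after 40.0 h.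

At the end Tuesday's flask stood 1.6 points short of its stall point, with 4.9 % of its nucleophile left and 98 % of its free base. One more flask, like Tuesday's but with 0.480 equiv of nucleophile, keeps the base time of 505 h, and half its equivalents put its stall point at 24.0 %. It gave 25.2 %, with 3.8 % of its nucleophile and 75 % of its electrophile still there.

The constants used here are made up; the rest is arithmetic.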